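**Easy step.** This flask takes the same charge of starting material as Saturday's run, with twice the free catalyst, so the first question is how far along Saturday's curve it stands.

| setting | Saturday's | flask |
|---|---|---|
| starting material | 2 M | 2.0 M |
| free catalyst | 50 mM | 100 mM |
| remark | run made earlier |  |
| time |  | 15 d |
- Saturday's (time / h: isomer of the product / %, target / %, starting material / %): 8.00: 34, 15, 35; 15.0: 40, 11, 21; 20.0: 44, 10, 15; 30.0: 53, 9, 15; 40.0: 51, 7, 11

(each reading ± 1.5 percentage points)
- on the list of suspects stand: target + free catalyst <-> isomer of the product + free catalyst; free catalyst + target -> spent catalyst; free catalyst + target -> free catalyst + over-reaction product; isomer of the product <-> starting material; starting material <-> target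
- no earlier run changes the charge of free catalyst; that part of a forecast is a guess
- share of isomer of the product in isomer of the product plus target at 15 min
- share of isomer of the product in isomer of the product plus target at 8.0 h
- share of isomer of the product in isomer of the product plus target at 15 d

**Saturday hours.** Multiplying the clock by the flask's free-catalyst charge over Saturday's charge gives 16.0 h at 8.0 h: these are the flask's Saturday hours, hours of Saturday's catalyst exposure. No earlier run changes that charge, so the rule is a guess. At 15 min they fall before Saturday's first reading, and at 15 d after its last, so the bracket here is for 8.0 h.

**The bracket.** Saturday's reading at 8.00 h gives this reckoning's floor for the isomer share, 69.4%, an estimate that carries the scatter: same clock, less catalyst. Its reading at 20.0 h gives the reckoned ceiling, 81.5%, with the same scatter: a longer clock, and more exposure by the guessed rule. Between that reading and 78.4% at 15.0 h, a straight line at the Saturday hours gives this reckoning's own 79.0%.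

**The forecast.** It stands at 10%, 80% and 90%, arguing that “Doubling the catalyst roughly doubles the integrated catalyst exposure”. Its middle figure lies inside the bracket, slightly above the straight line.

**The result.** The flask gives 25.6%, 82.2% and 91.8%; the middle value lies just above the reckoned ceiling, itself a scattered reading.

    target + free catalyst ⇌ isomer of the product + free catalyst, rate k1*[free catalyst]*[target] forward; the back reaction follows from the equilibrium constant (K = 11.0, k = 4.50 M⁻¹ h⁻¹)
    free catalyst + target → spent catalyst (k = 0.370 M⁻¹ h⁻¹)
    free catalyst + target → free catalyst + over-reaction product (k = 4.40 M⁻¹ h⁻¹)
    isomer of the product ⇌ starting material (k = 0.00500 h⁻¹)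
    starting material ⇌ target (K = 0.680, k = 0.150 h⁻¹)

**Where it went.** At 0.205 d target has a half-life of 0.090 d by over-reaction, shorter than the 0.42 d of free catalyst going to spent catalyst, and over-reaction uses target at 0.98 of its forward rate to isomer. At 15 d this flask holds 59.4% of the starting material charged as over-reaction product against 29.2% as isomer, with 0.0823% of the catalyst charged still free. For the neighbour charged with 0.060 M of free catalyst, the Saturday hours at 8.0 h come to 9.60 h, which reads 71.5% on a straight line between Saturday's readings, and that neighbour gives 72.9%.

The earlier runs and the new flask are calculated for substances that don't exist; scatter was added.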